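**Retrosynthetic overview**
- The spiro-epoxide comes last, by 12-OH-directed epoxidation of C11=C20. The 12α-OH comes from 1,2-reduction of an 11(20)-en-12-one, which keeps C12 unacylated while C2, C9, C13 and C14 are acetylated.
- Key disconnection: the C7–O bond together with C16–Cl, made in one 1,4-chloro-lactonisation of a ten-membered 5(16),6-diene carrying a C17 carboxamide arm. The γ-lactone is the last carbon-framework ring to form.
- The ten-membered ring is closed at C6=C7 by ethene/enyne metathesis followed by ring-closing metathesis of a ring A core with two arms.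
- The C10 arm comes from an acryloyl-anion addition (C9) and a propionamide aldol (C8, C17). The C1 arm comes from a chelate-controlled Grignard addition (C2).
- Ring A is made first by an enantioselective Diels–Alder reaction (C1, C10). Ring order: ring A, temporary γ-lactone, ten-membered ring, γ-lactone, epoxide.

Assumption: briarane numbering is used (C1 quaternary carbon with CH3-15, C2–C9 round the ten-membered ring, C10 ring-fusion CH, C11–C14 in ring A, C16 = CH2Cl, C17/C18/C19 = lactone CH/CH3/C=O, C20 = epoxide CH2); β is the face of CH3-15 and α the opposite face.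

**Step 1**
Reactants: 1 ethyl (E)-3-methyl-4-oxobut-2-enoate; 2 (E)-3-(tert-butyldimethylsilyloxy)-N,N-dimethylbuta-1,3-dien-1-amine
Product: 3 ring A Diels–Alder adduct (C1: β-CH3, α-CHO; C10: β-CO2Et; C14: α-NMe2; C12=C13 enol silane)
Conditions: 1-naphthyl-TADDOL (20 mol %, enantiomer giving the 1R,10S adduct), toluene, −78 °C, 48 h; used crude
Reagents that add atoms: none
Why: Hydrogen-bond-catalysed enantioselective Diels–Alder reaction, in which the nucleophilic CH2 terminus of 2 bonds to C10 (β to the activated formyl group), the (E)-alkene makes C2 and C9 trans, the endo formyl group puts 14-N cis to C2, and the TADDOL–formyl hydrogen bond with one naphthyl group covering one face fixes the absolute configuration at C1 and C10.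

**Step 2**
Reactants: 3 ring A Diels–Alder adduct; 4 (4-bromobut-1-yn-1-yl)trimethylsilane
Product: 8 enone lactone, via hydroxy ester 5 (not isolated), via masked lactone 6 (not isolated), via amino ketone 7 (not isolated)
Conditions: 4, Mg, THF, 25 °C; add to 3, THF, −78 → 25 °C; then 1 M HCl, THF, 0 → 25 °C
Reagents that add atoms: 4 as its Grignard reagent, [4-(trimethylsilyl)but-3-yn-1-yl]magnesium bromide, C[Si](C)(C)C#CCC[Mg]Br
Why: Cram-chelate Grignard addition followed by lactonisation and acid unmasking, in which magnesium bridges the 14α-NMe2 group and the formyl oxygen so that the carbon nucleophile enters past the small axial CH3-15 and sets C2 (2,14-anti), the alkoxide closes the trans-fused γ-lactone on the ester, and acid hydrolyses the enol silane and expels dimethylamine by E1cB elimination.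

**Step 3**
Reactants: 8 enone lactone
Product: 9 13α,14α-diol
Conditions: OsO4 (5 mol %), N-methylmorpholine N-oxide (1.5 equiv), citric acid (0.75 equiv), t-BuOH/acetone/H2O, 25 °C
Reagents that add atoms: osmium tetroxide O=[Os](=O)(=O)=O (catalytic oxygen carrier); N-methylmorpholine N-oxide C[N+]1([O-])CCOCC1; water O
Why: Upjohn dihydroxylation of the enone from the α face, because the axial CH3-15 next to C14 covers the β face as an angular methyl group does in steroidal 1-en-3-ones, which sets C13 and C14 as the cis-α-diol.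

**Step 4**
Reactants: 9 13α,14α-diol
Product: 10 11(20)-methylene ketone
Conditions: (CH2O)n (3 equiv), i-Pr2NH·CF3CO2H (1 equiv), CF3CO2H (10 mol %), THF, 65 °C
Reagents that add atoms: paraformaldehyde (as formaldehyde) C=O
Why: Mannich-type α-methylenation of a ketone, in which only the adduct at the CH2 group C11 can lose the amine, so the exocyclic enone is the sole exit and no stereocenter is formed.

**Step 5**
Reactants: 10 11(20)-methylene ketone
Product: 11 lactol tetraol
Conditions: i-Bu2AlH (6 equiv), CH2Cl2/THF, −78 °C; Rochelle salt work-up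
Reagents that add atoms: none
Why: Hydride reduction that stops the lactone at the aluminium lactolate and reduces the enone 1,2, which stores the C12 carbonyl as an allylic alcohol during the organometallic steps; the C12 centre (mainly α) and the lactol centre made here are erased in steps 9 and 6.

**Step 6**
Reactants: 11 lactol tetraol; 12 methoxyallene
Product: 14 vinyl ketone pentaol, via allenyl carbinol 13 (not isolated)
Conditions: 12 (9 equiv), n-BuLi, THF, −78 °C; MgBr2·OEt2, −78 → −40 °C; add 11, −78 → 0 °C; then 5% aq H2SO4, THF, 0 °C, 20 min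
Reagents that add atoms: methoxyallene COC=C=C; water O
Why: Chelate-controlled addition of a metallated alkoxyallene (acryloyl anion equivalent) to the ring-opened lactol, in which magnesium ties the C2 alkoxide to the C9 aldehyde oxygen, the nucleophile attacks the open face beside H10 (overriding Felkin–Anh) and sets C9, and dilute acid hydrolyses the allenyl ether to the vinyl ketone.

**Step 7**
Reactants: 14 vinyl ketone pentaol
Product: 15 pentakis(triethylsilyl) ether
Conditions: Et3SiOTf (7 equiv), 2,6-lutidine, CH2Cl2, −78 → 0 °C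
Reagents that add atoms: triethylsilyl triflate CC[Si](CC)(CC)OS(=O)(=O)C(F)(F)F
Why: Silyl ether formation with a silyl triflate, whose bulky non-chelating 9-OSiEt3 group switches the next carbonyl addition to Felkin–Anh control; no stereocenter changes.

**Step 8**
Reactants: 15 pentakis(triethylsilyl) ether; 16 N,N-dimethylpropanamide
Product: 18 hexaol enyne amide, via silylated aldol adduct 17 (not isolated)
Conditions: 16 (3 equiv), LiN(i-Pr)2, THF, −78 °C; add 15, −78 °C, 20 min; AcOH quench; then Bu4NF/AcOH (1:1, 8 equiv), THF, 0 → 25 °C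
Reagents that add atoms: N,N-dimethylpropanamide CCC(=O)N(C)C
Why: Kinetic 1,2-aldol addition of the (Z)-lithium amide enolate, in which polar Felkin–Anh attack anti to the C9–O bond sets C8, the Zimmerman–Traxler chair with the C9 branch equatorial and the vinyl group axial sets C17 (CH3-18 on the side of 8-OH in the later lactone), and buffered fluoride then removes all O- and C-silyl groups.

**Step 9**
Reactants: 18 hexaol enyne amide
Product: 19 12-ketone pentaol
Conditions: MnO2 (activated, 25 equiv), EtOAc/acetone, 25 °C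
Reagents that add atoms: none
Why: Chemoselective MnO2 oxidation, in which only the secondary allylic 12-OH reacts (8-OH is tertiary, the others are not allylic), so the exocyclic enone returns and C12 carries no hydroxyl group in the acetylation.

**Step 10**
Reactants: 19 12-ketone pentaol
Product: 20 2,9,13,14-tetraacetate
Conditions: Ac2O (10 equiv), pyridine, DMAP (10 mol %), CH2Cl2, 0 → 25 °C
Reagents that add atoms: acetic anhydride CC(=O)OC(C)=O
Why: DMAP-catalysed acetylation of the four secondary alcohols while the tertiary 8-OH does not react; no stereocenter changes.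

**Step 11**
Reactants: 20 2,9,13,14-tetraacetate
Product: 22 ten-membered (6Z)-5(16),6-diene, via butadienyl triene 21 (not isolated)
Conditions: second-generation Hoveyda–Grubbs catalyst (2 × 7 mol %), ethene (1 atm), toluene, 25 °C; then argon sparge, dilution to 1 mM, 80 °C
Reagents that add atoms: ethene C=C
Why: Tandem enyne cross metathesis with ethene and ring-closing diene–ene metathesis, in which the alkyne becomes the 2-substituted butadiene (C16 from ethene), the trans-diequatorial arms on ring A hold the chain ends close, the ten-membered ring favours the (Z)-C6=C7 bond, and the electron-poor 1,1-disubstituted enone alkene is a spectator.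

**Step 12**
Reactants: 22 ten-membered (6Z)-5(16),6-diene
Product: 24 chlorolactone enone, via chloro iminium lactone salt 23 (not isolated)
Conditions: 1,3-dichloro-5,5-dimethylhydantoin (1.05 equiv), Ph3P=S (10 mol %), 4 Å MS, CH2Cl2, −40 °C; then pH 4.5 acetate buffer/THF, 0 °C
Reagents that add atoms: 1,3-dichloro-5,5-dimethylhydantoin CC1(C)N(Cl)C(=O)N(Cl)C1=O; water O
Why: Proposed new method: Lewis-base-catalysed 1,4-chloro-iminolactonisation of a semicyclic 2-substituted 1,3-diene, in which Ph3P=S takes Cl+ from the N-chlorohydantoin and hands it to the unhindered terminal carbon C16, the resulting C5–C6–C7 allyl cation is trapped 5-exo at C7 by the amide oxygen (forming the C7–O bond and the γ-lactone ring) from the face that carries the C17 arm when the small 8-OH eclipses the (Z)-C6=C7 bond to avoid A1,3 strain, which sets C7 with H7 syn to C9, the ten-membered ring keeps C4 and C7 cis on the new C5=C6 bond, the enone alkene is too electron-poor to compete, and mildly acidic hydrolysis of the iminium ether gives the lactone; the closest known reaction types are the catalysed 1,2-chlorolactonisation of alkenoic acids with N-chlorohydantoins, the halolactonisation of unsaturated tertiary amides and the 1,4-bromolactonisation of conjugated enynes, none of which has been shown with chlorine on a medium-ring diene.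

**Step 13**
Reactants: 24 chlorolactone enone
Product: 25 12α-allylic alcohol
Conditions: NaBH4, CeCl3·7H2O, MeOH/CH2Cl2, −78 °C
Reagents that add atoms: none
Why: Luche reduction, in which the axial 14α-acetate blocks the axial α trajectory so that hydride comes from the β face and gives the axial 12α-alcohol, while allylic chloride, lactone and acetates survive at −78 °C.

**Step 14**
Reactants: 25 12α-allylic alcohol
Product: 26 CNP0330408.1 (target)
Conditions: VO(acac)2 (5 mol %), t-BuOOH (decane, 1.5 equiv), CH2Cl2, 0 °C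
Reagents that add atoms: tert-butyl hydroperoxide CC(C)(C)OO
Why: Vanadium-catalysed hydroxyl-directed epoxidation of an allylic alcohol, in which the peroxide bound to vanadium on the axial 12α-OH delivers oxygen to the α face of C11=C20 and sets C11, while the electron-poor C5=C6 bond is untouched.

**Compound list**
1 | ethyl (E)-3-methyl-4-oxobut-2-enoate | CCOC(=O)/C=C(\C)C=O | starting material
2 | (E)-3-(tert-butyldimethylsilyloxy)-N,N-dimethylbuta-1,3-dien-1-amine | CN(C)/C=C/C(=C)O[Si](C)(C)C(C)(C)C | starting material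
3 | ring A Diels–Alder adduct: cyclohexene with C1 (β-CH3, α-CHO), C10 (β-CO2Et, α-H), C14 (α-NMe2), C12=C13 bearing 12-OTBS | C1=C(O[Si](C)(C)C(C)(C)C)C[C@H](C(=O)OCC)[C@@](C)(C=O)[C@H]1N(C)C | intermediate
4 | (4-bromobut-1-yn-1-yl)trimethylsilane | C[Si](C)(C)C#CCCBr | starting material
5 | hydroxy ester: 3 with CHO turned into the C2 carbinol CH(OH)CH2CH2C≡CSiMe3, 2-OH anti to 14-N | C1=C(O[Si](C)(C)C(C)(C)C)C[C@H](C(=O)OCC)[C@@](C)([C@@H](O)CCC#C[Si](C)(C)C)[C@H]1N(C)C | intermediate
6 | masked lactone: trans-fused γ-lactone O2–C9(=O), enol silane and 14α-NMe2 still in place | C1=C(O[Si](C)(C)C(C)(C)C)C[C@@H]2C(=O)O[C@@H](CCC#C[Si](C)(C)C)[C@@]2(C)[C@H]1N(C)C | intermediate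
7 | amino ketone: 12-ketone with 14α-NMe2, trans-fused γ-lactone | O=C1C[C@H](N(C)C)[C@]2(C)[C@H](CCC#C[Si](C)(C)C)OC(=O)[C@H]2C1 | intermediate
8 | enone lactone: 13-en-12-one, trans-fused O2–C9 γ-lactone, C2 side chain CH2CH2C≡CSiMe3 trans to CH3-15 on the lactone ring | O=C1C=C[C@]2(C)[C@H](CCC#C[Si](C)(C)C)OC(=O)[C@H]2C1 | intermediate
9 | 13α,14α-diol of 8 (12-ketone) | O=C1[C@H](O)[C@H](O)[C@]2(C)[C@H](CCC#C[Si](C)(C)C)OC(=O)[C@H]2C1 | intermediate
10 | 11(20)-methylene ketone: 9 with C11=CH2 | C=C1C(=O)[C@H](O)[C@H](O)[C@]2(C)[C@H](CCC#C[Si](C)(C)C)OC(=O)[C@H]21 | intermediate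
11 | lactol tetraol: 12α,13α,14α-triol, C11=CH2, C9 lactol (anomers) | C=C1[C@H](O)[C@H](O)[C@H](O)[C@]2(C)[C@H](CCC#C[Si](C)(C)C)OC(O)[C@H]21 | intermediate
12 | methoxyallene (1-methoxypropa-1,2-diene) | COC=C=C | starting material
13 | allenyl carbinol: open pentaol with C9 carbinol bonded to C(OMe)=C=CH2 | C=C1[C@H](O)[C@H](O)[C@H](O)[C@](C)([C@@H](O)CCC#C[Si](C)(C)C)[C@H]1[C@H](O)C(OC)=C=C | intermediate
14 | vinyl ketone pentaol: 2,9,12α,13α,14α-pentaol with C8 vinyl ketone | C=C1[C@H](O)[C@H](O)[C@H](O)[C@](C)([C@@H](O)CCC#C[Si](C)(C)C)[C@H]1[C@H](O)C(=O)C=C | intermediate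
15 | pentakis(triethylsilyl) ether of 14 | C=C1[C@H](O[Si](CC)(CC)CC)[C@H](O[Si](CC)(CC)CC)[C@H](O[Si](CC)(CC)CC)[C@](C)([C@@H](O[Si](CC)(CC)CC)CCC#C[Si](C)(C)C)[C@H]1[C@H](O[Si](CC)(CC)CC)C(=O)C=C | intermediate
16 | N,N-dimethylpropanamide | CCC(=O)N(C)C | starting material
17 | silylated aldol adduct: tertiary 8-OH, 8-vinyl, C17 CH(CH3)CONMe2 | C=C1[C@H](O[Si](CC)(CC)CC)[C@H](O[Si](CC)(CC)CC)[C@H](O[Si](CC)(CC)CC)[C@](C)([C@@H](O[Si](CC)(CC)CC)CCC#C[Si](C)(C)C)[C@H]1[C@H](O[Si](CC)(CC)CC)[C@@](O)(C=C)[C@@H](C)C(=O)N(C)C | intermediate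
18 | hexaol enyne amide: 17 without silyl groups, terminal alkyne | C=C1[C@H](O)[C@H](O)[C@H](O)[C@](C)([C@@H](O)CCC#C)[C@H]1[C@H](O)[C@@](O)(C=C)[C@@H](C)C(=O)N(C)C | intermediate
19 | 12-ketone pentaol: 11(20)-en-12-one | C=C1C(=O)[C@H](O)[C@H](O)[C@](C)([C@@H](O)CCC#C)[C@H]1[C@H](O)[C@@](O)(C=C)[C@@H](C)C(=O)N(C)C | intermediate
20 | 2,9,13,14-tetraacetate of 19 (8-OH free) | C=C1C(=O)[C@H](OC(C)=O)[C@H](OC(C)=O)[C@](C)([C@@H](OC(C)=O)CCC#C)[C@H]1[C@H](OC(C)=O)[C@@](O)(C=C)[C@@H](C)C(=O)N(C)C | intermediate
21 | butadienyl triene: alkyne of 20 turned into C5(=CH2)–CH=CH2 | C=C1C(=O)[C@H](OC(C)=O)[C@H](OC(C)=O)[C@](C)([C@@H](OC(C)=O)CCC(=C)C=C)[C@H]1[C@H](OC(C)=O)[C@@](O)(C=C)[C@@H](C)C(=O)N(C)C | intermediate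
22 | ten-membered (6Z)-5(16),6-diene with 8-OH and the C17 amide arm | C=C1C(=O)[C@H](OC(C)=O)[C@H](OC(C)=O)[C@]2(C)[C@@H](OC(C)=O)CCC(=C)/C=C\[C@@](O)([C@@H](C)C(=O)N(C)C)[C@@H](OC(C)=O)[C@H]21 | intermediate
23 | chloro iminium lactone salt: C7–O closed, C19=N+Me2, 16-Cl, 1-chloro-5,5-dimethylhydantoin anion | C=C1C(=O)[C@H](OC(C)=O)[C@H](OC(C)=O)[C@]2(C)[C@@H](OC(C)=O)CC/C(CCl)=C\[C@@H]3OC(=[N+](C)C)[C@H](C)[C@@]3(O)[C@@H](OC(C)=O)[C@H]21.CC1(C)N(Cl)C(=O)[N-]C1=O | intermediate
24 | chlorolactone enone: 16-chloro-5-ene (C4 and C7 cis), 7,19-γ-lactone, 8-OH, 11(20)-en-12-one, four acetates | C=C1C(=O)[C@H](OC(C)=O)[C@H](OC(C)=O)[C@]2(C)[C@@H](OC(C)=O)CC/C(CCl)=C\[C@@H]3OC(=O)[C@H](C)[C@@]3(O)[C@@H](OC(C)=O)[C@H]21 | intermediate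
25 | 12α-allylic alcohol of 24 | C=C1[C@H](O)[C@H](OC(C)=O)[C@H](OC(C)=O)[C@]2(C)[C@@H](OC(C)=O)CC/C(CCl)=C\[C@@H]3OC(=O)[C@H](C)[C@@]3(O)[C@@H](OC(C)=O)[C@H]21 | intermediate
26 | CNP0330408.1: 11α,20-epoxide of 25 | CC(=O)O[C@H]1[C@@H](O)[C@]2(CO2)[C@@H]2[C@H](OC(C)=O)[C@@]3(O)[C@H](/C=C(/CCl)CC[C@H](OC(C)=O)[C@@]2(C)[C@H]1OC(C)=O)OC(=O)[C@@H]3C | target

**Step count**
- Total steps: 14
- Longest linear sequence: 14 (from 1 and 2 to 26; compounds 4, 12 and 16 are bought)

**Three steps most likely to fail**

Step 12 (the proposed new step). The risks are 1,2- instead of 1,4-addition, the wrong diene conformer, and capture by the 9-acetate.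
- The fallback sets out from 22 and comes back at 24, and uses only known chemistry.
- Classical iodolactonisation of the unsaturated tertiary amide (I2, THF/H2O, NaH2PO4, 0 °C) closes the amide oxygen on C7 and releases the amine on hydrolysis.
- The allylic iodide equilibrates to the primary 16-iodo lactone F1.
- Halide exchange with LiCl (10 equiv, acetone/DMF, 25 °C) then gives 24, so chlorine enters as a nucleophile and not as an electrophile.

Step 11 (ten-membered ring by metathesis next to a fully substituted carbinol). The risks are dimerisation and no closure.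
- The fallback sets out from 20 and comes back at 24. It forms C5–C6 instead of C6=C7.
- Markovnikov hydroiodination of the terminal alkyne (B-iodo-9-borabicyclo[3.3.1]nonane, CH2Cl2, −20 °C, then AcOH) gives the 2-iodoalkene F2.
- An intramolecular Heck reaction (Pd(OAc)2, PPh3, Ag2CO3, MeCN, 2 mM, 60 °C) onto the C8 vinyl group gives the (6E)-macrocyclic diene F3. C8 carries no hydrogen, so the diene is the only β-hydride product.
- F3 gives the same allyl cation under the conditions of step 12 and so delivers 24.

Step 8 (two stereocenters on an enolisable vinyl ketone; C17 is the weak point).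
- The fallback sets out from 15 and comes back at 17. It sets C17 by protonation rather than in the C–C bond formation.
- The aldol is run without regard to C17.
- The 17-epimeric aldol adduct F4, or the mixture, is turned with LiN(i-Pr)2 (2.5 equiv, THF, −78 → −40 °C) into the lithium-chelated alkoxide–enolate.
- It is then protonated at −78 °C with 2,6-di-tert-butyl-4-methylphenol from the face away from the C9 branch. This is the proton counterpart of the Fráter–Seebach alkylation, and it gives 17.

**Further compounds**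
F1 | step 12 | 16-iodo lactone (24 with I in place of Cl) | C=C1C(=O)[C@H](OC(C)=O)[C@H](OC(C)=O)[C@]2(C)[C@@H](OC(C)=O)CC/C(CI)=C\[C@@H]3OC(=O)[C@H](C)[C@@]3(O)[C@@H](OC(C)=O)[C@H]21
F2 | step 11 | 2-iodoalkene (20 with C5(I)=CH2 in place of the alkyne) | C=C1C(=O)[C@H](OC(C)=O)[C@H](OC(C)=O)[C@](C)([C@@H](OC(C)=O)CCC(I)=C)[C@H]1[C@H](OC(C)=O)[C@@](O)(C=C)[C@@H](C)C(=O)N(C)C
F3 | step 11 | (6E)-macrocyclic diene (6E isomer of 22) | C=C1C(=O)[C@H](OC(C)=O)[C@H](OC(C)=O)[C@]2(C)[C@@H](OC(C)=O)CCC(=C)/C=C/[C@@](O)([C@@H](C)C(=O)N(C)C)[C@@H](OC(C)=O)[C@H]21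
F4 | step 8 | 17-epimeric aldol adduct (17-epimer of 17) | C=C1[C@H](O[Si](CC)(CC)CC)[C@H](O[Si](CC)(CC)CC)[C@H](O[Si](CC)(CC)CC)[C@](C)([C@@H](O[Si](CC)(CC)CC)CCC#C[Si](C)(C)C)[C@H]1[C@H](O[Si](CC)(CC)CC)[C@@](O)(C=C)[C@H](C)C(=O)N(C)C
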